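## Retrosynthetic overview

1. The butenolide is closed last, from α-hydroxy ketone 22 and Ph3P=C=C=O. The side-chain CH2OH comes from i-Bu2AlH opening of a temporary six-membered lactone.
2. Key disconnection: the bond between the allylic CH2 of the side chain and C5 of the butenolide. It is made by a catalytic asymmetric vinylogous aldol–lactonisation of the α-alkylated but-3-enoate 12 (its γ-carbon becomes that CH2) with the masked dihydroxyacetone aldehyde 16.
3. Enabling feature: on the trisubstituted C=C the CH2OH carbon is cis to that CH2, hence 1,5 to the ring oxygen on butenolide C5 (O–C5–CH2–CH=C–CH2OH). One oxidation level up these six atoms form a 5,6-dihydro-2H-pyran-2-one, which fixes the Z geometry and is cleaved afterwards.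
4. Donor 12: dihydro-β-ionone → terminal alkyne → allylic oxidation and CBS reduction (ring carbinol) → zirconium-catalysed carboalumination/ethylene oxide (E alkene) → iodide → dianion alkylation.
5. Ring order: cyclohexene (bought), temporary dihydropyranone (step 12, opened in step 13), butenolide (step 16).

Key step: step 12

Remark: the α-carbon of 11 and 12 is a stereocentre of no consequence (it becomes sp2 in step 12); both are carried as mixtures of epimers.
Remark: deprotonated forms of numbered compounds (enolates, alkoxides, acetylides, ate complexes) are counted with their parent compound and get no number.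
Short names: TBS = tert-butyldimethylsilyl; TBDPS = tert-butyldiphenylsilyl; "ring A" = (3S)-3-(TBS-oxy)-2,6,6-trimethylcyclohex-1-en-1-yl; "chain B" = (E)-4-methyl-6-(ring A)hex-3-en-1-yl.

## Route

Step 1
Reactants: 1 dihydro-β-ionone, 4-(2,6,6-trimethylcyclohex-1-en-1-yl)butan-2-one
Product: 3 2-(but-3-yn-1-yl)-1,3,3-trimethylcyclohex-1-ene, via enol diethyl phosphate 2 (not isolated)
Conditions: LiN(i-Pr)2 (1.05 equiv), THF, −78 °C; ClP(O)(OEt)2, −78 °C → rt; LiN(i-Pr)2 (2.3 equiv), −78 °C → rt; H2O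
Reagents that add atoms: none
Why: Kinetic enolisation at the methyl group, O-phosphorylation and base-induced β-elimination of the terminal enol phosphate (methyl ketone to terminal alkyne conversion) should give the alkyne without touching the tetrasubstituted ring alkene.

Step 2
Reactants: 3 2-(but-3-yn-1-yl)-1,3,3-trimethylcyclohex-1-ene
Product: 4 3-(but-3-yn-1-yl)-2,4,4-trimethylcyclohex-2-en-1-one
Conditions: CrO3, 3,5-dimethylpyrazole, CH2Cl2, −20 °C
Reagents that add atoms: chromium trioxide, O=[Cr](=O)=O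
Why: Allylic oxidation by the hexavalent chromium–3,5-dimethylpyrazole complex should attack the only unhindered secondary allylic CH2 (ring CH2 next to the methyl-bearing alkene carbon), since the chain allylic CH2 is shielded by the gem-dimethyl group and the propargylic CH2 reacts far more slowly at −20 °C.

Step 3
Reactants: 4 3-(but-3-yn-1-yl)-2,4,4-trimethylcyclohex-2-en-1-one
Product: 5 (S)-3-(but-3-yn-1-yl)-2,4,4-trimethylcyclohex-2-en-1-ol
Conditions: (R)-2-methyl-CBS-oxazaborolidine (0.2 equiv), catecholborane (1.5 equiv), toluene, −78 °C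
Reagents that add atoms: none
Why: Corey–Bakshi–Shibata reduction with the alkenyl arm as the large group should deliver hydride to the face that gives the (S)-allylic alcohol (the antipodal catalyst would be used should the sense prove opposite), and catecholborane at −78 °C does not hydroborate the terminal alkyne.

Step 4
Reactants: 5 (S)-3-(but-3-yn-1-yl)-2,4,4-trimethylcyclohex-2-en-1-ol
Product: 6 (S)-[3-(but-3-yn-1-yl)-2,4,4-trimethylcyclohex-2-en-1-yl]oxy(tert-butyl)dimethylsilane
Conditions: TBSCl, imidazole, DMF, rt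
Reagents that add atoms: tert-butyldimethylsilyl chloride, CC(C)(C)[Si](C)(C)Cl
Why: Standard silylation of a secondary alcohol protects the ring carbinol against the organometallic, basic and reducing steps that follow.

Step 5
Reactants: 6 (S)-[3-(but-3-yn-1-yl)-2,4,4-trimethylcyclohex-2-en-1-yl]oxy(tert-butyl)dimethylsilane
Product: 8 (E)-4-methyl-6-(ring A)hex-3-en-1-ol, via alkenyldimethylalane 7 (not isolated)
Conditions: Me3Al (2.5 equiv), Cp2ZrCl2 (0.25 equiv), CH2Cl2, 0 °C → rt; volatiles removed; n-BuLi, THF/hexane, −78 °C; ethylene oxide, −78 °C → rt; aq. NH4Cl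
Reagents that add atoms: trimethylaluminium, C[Al](C)C; ethylene oxide, C1CO1
Why: Zirconium-catalysed syn-carboalumination (Negishi methylalumination) places methyl and aluminium cis with aluminium on the terminal carbon, and the derived alanate opens ethylene oxide with retention at the alkenyl carbon, which should fix the E-trisubstituted alkene.

Step 6
Reactants: 8 (E)-4-methyl-6-(ring A)hex-3-en-1-ol
Product: 9 (E)-1-iodo-4-methyl-6-(ring A)hex-3-ene (chain B iodide)
Conditions: I2, PPh3, imidazole, CH2Cl2, 0 °C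
Reagents that add atoms: iodine, II
Why: Appel-type iodination of a primary alcohol proceeds under neutral conditions that leave the silyl ether and both alkenes untouched.

Step 7
Reactants: 9 chain B iodide; 10 but-3-enoic acid
Product: 11 2-(chain B)but-3-enoic acid (mixture of α-epimers)
Conditions: 10, LiN(i-Pr)2 (2.2 equiv), THF, −78 → 0 °C; then 9, DMPU, −78 °C → rt; 1 M HCl
Reagents that add atoms: none
Why: Alkylation of the dienediolate (dianion) of but-3-enoic acid with a primary iodide occurs mainly at the α-carbon and should give the α-alkylated β,γ-unsaturated acid, whose new stereocentre is erased in step 12.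

Step 8
Reactants: 11 2-(chain B)but-3-enoic acid
Product: 12 phenyl 2-(chain B)but-3-enoate (mixture of α-epimers)
Conditions: PhOH, DCC, DMAP (5 mol%), CH2Cl2, 0 °C
Reagents that add atoms: phenol, Oc1ccccc1
Why: Steglich esterification at 0 °C with little DMAP should give the aryl ester (more acidic α-proton, good leaving group for the later lactonisation) without moving the double bond into conjugation.

Step 9
Reactants: 13 1,3-dihydroxyacetone dimer, 2,5-bis(hydroxymethyl)-1,4-dioxane-2,5-diol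
Product: 14 2,2-dimethoxypropane-1,3-diol
Conditions: HC(OMe)3, MeOH, TsOH·H2O (cat.), rt; Na2CO3
Reagents that add atoms: methanol, CO; trimethyl orthoformate, COC(OC)OC
Why: Acid-catalysed ketalisation in methanol, driven by the orthoformate as water scavenger, cracks the dimer and masks the ketone as its dimethyl ketal.

Step 10
Reactants: 14 2,2-dimethoxypropane-1,3-diol
Product: 15 3-(TBDPS-oxy)-2,2-dimethoxypropan-1-ol
Conditions: NaH (1.0 equiv), THF, 0 °C; TBDPSCl (1.0 equiv), 0 °C → rt
Reagents that add atoms: tert-butyldiphenylsilyl chloride, CC(C)(C)[Si](Cl)(c1ccccc1)c1ccccc1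
Why: Monosilylation of a symmetrical diol through its sparingly soluble monosodium alkoxide should stop at the mono ether.

Step 11
Reactants: 15 3-(TBDPS-oxy)-2,2-dimethoxypropan-1-ol
Product: 16 3-(TBDPS-oxy)-2,2-dimethoxypropanal
Conditions: (COCl)2, DMSO, CH2Cl2, −78 °C; Et3N, −78 → 0 °C; used freshly
Reagents that add atoms: none
Why: Swern oxidation gives an aldehyde with a quaternary α-carbon that can neither enolise nor epimerise and is activated by the two α-alkoxy groups.

Step 12
Reactants: 12 phenyl 2-(chain B)but-3-enoate; 16 3-(TBDPS-oxy)-2,2-dimethoxypropanal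
Product: 18 (6S)-3-(chain B)-6-[1,1-dimethoxy-2-(TBDPS-oxy)ethyl]-5,6-dihydro-2H-pyran-2-one, via open-chain Z aldol adduct 17 (not isolated)
Conditions: [Cu(MeCN)4]PF6 (10 mol%), DTBM-SEGPHOS (11 mol%, enantiomer chosen for the 6S lactone), Et3N (30 mol%), THF, −20 °C → rt
Reagents that add atoms: none
Why: Proposed new method: a monovalent copper–bisphosphine complex and the amine should enolise phenyl ester 12 (α-proton allylic and next to an aryl ester) to a copper dienolate whose α-carbon is blocked by chain B, so that the γ-carbon adds to the aldehyde 16 through a closed, copper-bridged transition state that delivers the Z enoate 17; the copper alkoxide then attacks the cis phenyl ester to close the lactone, and the released phenoxide turns the catalyst over. The closest known reaction type is the direct catalytic asymmetric vinylogous aldol–lactonisation of α-unbranched β,γ-unsaturated esters with aldehydes under monovalent copper and a bulky chiral bisphosphine; the extension lies in the α-alkyl donor and the α,α-dialkoxy aldehyde. The six-membered lactone closes by 6-exo-trig acyl substitution, and only the Z adduct can close, so the ring both proves and locks the alkene geometry (future CH2OH carbon cis to the new CH2). The one new stereocentre, C6 of the lactone (later C5 of the butenolide), should be set by the chiral ligand, which shields one face of the aldehyde in the bridged transition state, the remote silyl ether centre having no influence (the sense of induction is not assigned in advance). The step needs γ- over α-attack (secured by the α-substituent), 1,2-addition without self-condensation (secured by the quaternary α-carbon of 16) and no drift of the donor double bond into conjugation (secured by the mild base and low temperature).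

Step 13
Reactants: 18 (6S)-3-(chain B)-6-[1,1-dimethoxy-2-(TBDPS-oxy)ethyl]-5,6-dihydro-2H-pyran-2-one
Product: 20 (2Z,5S)-2-(chain B)-6,6-dimethoxy-7-(TBDPS-oxy)hept-2-ene-1,5-diol, via lactol 19 (not isolated)
Conditions: i-Bu2AlH (4 equiv), CH2Cl2, −78 → 0 °C; aq. KNaC4H4O6 (potassium sodium tartrate)
Reagents that add atoms: none
Why: 1,2-Reduction of the α,β-unsaturated lactone through the lactol opens the temporary ring to the allylic diol, with the Z geometry carried over from the ring and the C–O bond at the stereocentre never broken.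

Step 14
Reactants: 20 (2Z,5S)-2-(chain B)-6,6-dimethoxy-7-(TBDPS-oxy)hept-2-ene-1,5-diol
Product: 21 (2Z,5S)-2-(chain B)-6,6-dimethoxy-1,7-bis(TBDPS-oxy)hept-2-en-5-ol
Conditions: TBDPSCl (1.05 equiv), imidazole, CH2Cl2, 0 °C
Reagents that add atoms: tert-butyldiphenylsilyl chloride, CC(C)(C)[Si](Cl)(c1ccccc1)c1ccccc1
Why: Silylation should be selective for the primary allylic alcohol, because the secondary alcohol sits next to the quaternary ketal carbon.

Step 15
Reactants: 21 (2Z,5S)-2-(chain B)-6,6-dimethoxy-1,7-bis(TBDPS-oxy)hept-2-en-5-ol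
Product: 22 (3S,5Z)-6-(chain B)-3-hydroxy-1,7-bis(TBDPS-oxy)hept-5-en-2-one
Conditions: PPTS (0.2 equiv), acetone/H2O (10:1), 40 °C
Reagents that add atoms: water, O
Why: Mild acid hydrolysis of the acyclic dimethyl ketal should unmask the ketone faster than the TBDPS and secondary TBS ethers are lost.

Step 16
Reactants: 22 (3S,5Z)-6-(chain B)-3-hydroxy-1,7-bis(TBDPS-oxy)hept-5-en-2-one
Product: 24 (5S)-5-[(2Z)-3-(chain B)-4-(TBDPS-oxy)but-2-en-1-yl]-4-[(TBDPS-oxy)methyl]furan-2(5H)-one, via phosphoranylidene acetate 23 (not isolated)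
Conditions: Ph3P=C=C=O (1.3 equiv), toluene, 90 °C
Reagents that add atoms: (triphenylphosphoranylidene)ketene (Bestmann ylide), O=C=C=P(c1ccccc1)(c1ccccc1)c1ccccc1
Why: Addition of the only free hydroxyl to the Bestmann ylide followed by intramolecular Wittig olefination of the activated ketone is the standard butenolide synthesis from α-hydroxy ketones, and its neutral conditions should leave the carbinol stereocentre (C–O bond untouched) intact.

Step 17
Reactants: 24 (5S)-5-[(2Z)-3-(chain B)-4-(TBDPS-oxy)but-2-en-1-yl]-4-[(TBDPS-oxy)methyl]furan-2(5H)-one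
Product: 25 (5S)-4-(hydroxymethyl)-5-{(2Z,6E)-3-(hydroxymethyl)-9-[(3S)-3-hydroxy-2,6,6-trimethylcyclohex-1-en-1-yl]-7-methylnona-2,6-dien-1-yl}furan-2(5H)-one (target)
Conditions: HF·pyridine, pyridine, THF, 0 °C → rt
Reagents that add atoms: none
Why: Global desilylation with buffered HF·pyridine removes all three silyl ethers under non-basic conditions, chosen because basic fluoride could epimerise C5 of the butenolide through its 2-oxyfuran anion.

## Compound list

1 | dihydro-β-ionone | CC(=O)CCC1=C(C)CCCC1(C)C | starting material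
2 | diethyl 4-(2,6,6-trimethylcyclohex-1-en-1-yl)but-1-en-2-yl phosphate | C=C(CCC1=C(C)CCCC1(C)C)OP(=O)(OCC)OCC | intermediate (not isolated)
3 | 2-(but-3-yn-1-yl)-1,3,3-trimethylcyclohex-1-ene | C#CCCC1=C(C)CCCC1(C)C | intermediate
4 | 3-(but-3-yn-1-yl)-2,4,4-trimethylcyclohex-2-en-1-one | C#CCCC1=C(C)C(=O)CCC1(C)C | intermediate
5 | (S)-3-(but-3-yn-1-yl)-2,4,4-trimethylcyclohex-2-en-1-ol | C#CCCC1=C(C)[C@@H](O)CCC1(C)C | intermediate
6 | TBS ether of 5 | C#CCCC1=C(C)[C@@H](O[Si](C)(C)C(C)(C)C)CCC1(C)C | intermediate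
7 | dimethyl[(E)-2-methyl-4-(ring A)but-1-en-1-yl]alane | C[Al](C)/C=C(\C)CCC1=C(C)[C@@H](O[Si](C)(C)C(C)(C)C)CCC1(C)C | intermediate (not isolated)
8 | (E)-4-methyl-6-(ring A)hex-3-en-1-ol | OCC/C=C(\C)CCC1=C(C)[C@@H](O[Si](C)(C)C(C)(C)C)CCC1(C)C | intermediate
9 | (E)-1-iodo-4-methyl-6-(ring A)hex-3-ene | ICC/C=C(\C)CCC1=C(C)[C@@H](O[Si](C)(C)C(C)(C)C)CCC1(C)C | intermediate
10 | but-3-enoic acid | C=CCC(=O)O | starting material
11 | 2-(chain B)but-3-enoic acid | C=CC(CC/C=C(\C)CCC1=C(C)[C@@H](O[Si](C)(C)C(C)(C)C)CCC1(C)C)C(=O)O | intermediate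
12 | phenyl 2-(chain B)but-3-enoate | C=CC(CC/C=C(\C)CCC1=C(C)[C@@H](O[Si](C)(C)C(C)(C)C)CCC1(C)C)C(=O)Oc1ccccc1 | intermediate
13 | 1,3-dihydroxyacetone dimer | OCC1(O)COC(O)(CO)CO1 | starting material
14 | 2,2-dimethoxypropane-1,3-diol | COC(CO)(CO)OC | intermediate
15 | 3-(TBDPS-oxy)-2,2-dimethoxypropan-1-ol | COC(CO)(OC)CO[Si](c1ccccc1)(c1ccccc1)C(C)(C)C | intermediate
16 | 3-(TBDPS-oxy)-2,2-dimethoxypropanal | COC(C=O)(OC)CO[Si](c1ccccc1)(c1ccccc1)C(C)(C)C | intermediate
17 | phenyl (2Z,5S)-2-(chain B)-5-hydroxy-6,6-dimethoxy-7-(TBDPS-oxy)hept-2-enoate | O=C(Oc1ccccc1)/C(CC/C=C(\C)CCC1=C(C)[C@@H](O[Si](C)(C)C(C)(C)C)CCC1(C)C)=C\C[C@H](O)C(OC)(OC)CO[Si](c1ccccc1)(c1ccccc1)C(C)(C)C | intermediate (not isolated)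
18 | (6S)-3-(chain B)-6-[1,1-dimethoxy-2-(TBDPS-oxy)ethyl]-5,6-dihydro-2H-pyran-2-one | O=C1C(CC/C=C(\C)CCC2=C(C)[C@@H](O[Si](C)(C)C(C)(C)C)CCC2(C)C)=CC[C@@H](C(OC)(OC)CO[Si](c2ccccc2)(c2ccccc2)C(C)(C)C)O1 | intermediate
19 | (6S)-3-(chain B)-6-[1,1-dimethoxy-2-(TBDPS-oxy)ethyl]-5,6-dihydro-2H-pyran-2-ol (lactol, anomers) | OC1C(CC/C=C(\C)CCC2=C(C)[C@@H](O[Si](C)(C)C(C)(C)C)CCC2(C)C)=CC[C@@H](C(OC)(OC)CO[Si](c2ccccc2)(c2ccccc2)C(C)(C)C)O1 | intermediate (not isolated)
20 | (2Z,5S)-2-(chain B)-6,6-dimethoxy-7-(TBDPS-oxy)hept-2-ene-1,5-diol | OC/C(CC/C=C(\C)CCC1=C(C)[C@@H](O[Si](C)(C)C(C)(C)C)CCC1(C)C)=C\C[C@H](O)C(OC)(OC)CO[Si](c1ccccc1)(c1ccccc1)C(C)(C)C | intermediate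
21 | (2Z,5S)-2-(chain B)-6,6-dimethoxy-1,7-bis(TBDPS-oxy)hept-2-en-5-ol | CC(C)(C)[Si](c1ccccc1)(c1ccccc1)OC/C(CC/C=C(\C)CCC1=C(C)[C@@H](O[Si](C)(C)C(C)(C)C)CCC1(C)C)=C\C[C@H](O)C(OC)(OC)CO[Si](c1ccccc1)(c1ccccc1)C(C)(C)C | intermediate
22 | (3S,5Z)-6-(chain B)-3-hydroxy-1,7-bis(TBDPS-oxy)hept-5-en-2-one | CC(C)(C)[Si](c1ccccc1)(c1ccccc1)OC/C(CC/C=C(\C)CCC1=C(C)[C@@H](O[Si](C)(C)C(C)(C)C)CCC1(C)C)=C\C[C@H](O)C(=O)CO[Si](c1ccccc1)(c1ccccc1)C(C)(C)C | intermediate
23 | O-[(triphenylphosphoranylidene)acetyl] ester of 22 | CC(C)(C)[Si](c1ccccc1)(c1ccccc1)OC/C(CC/C=C(\C)CCC1=C(C)[C@@H](O[Si](C)(C)C(C)(C)C)CCC1(C)C)=C\C[C@H](OC(=O)C=P(c1ccccc1)(c1ccccc1)c1ccccc1)C(=O)CO[Si](c1ccccc1)(c1ccccc1)C(C)(C)C | intermediate (not isolated)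
24 | (5S)-5-[(2Z)-3-(chain B)-4-(TBDPS-oxy)but-2-en-1-yl]-4-[(TBDPS-oxy)methyl]furan-2(5H)-one | CC(C)(C)[Si](c1ccccc1)(c1ccccc1)OC/C(CC/C=C(\C)CCC1=C(C)[C@@H](O[Si](C)(C)C(C)(C)C)CCC1(C)C)=C\C[C@@H]1OC(=O)C=C1CO[Si](c1ccccc1)(c1ccccc1)C(C)(C)C | intermediate
25 | (5S)-4-(hydroxymethyl)-5-{(2Z,6E)-3-(hydroxymethyl)-9-[(3S)-3-hydroxy-2,6,6-trimethylcyclohex-1-en-1-yl]-7-methylnona-2,6-dien-1-yl}furan-2(5H)-one | CC1=C(CC/C(C)=C/CC/C(=C/C[C@@H]2OC(=O)C=C2CO)CO)C(C)(C)CC[C@@H]1O | target

## Step count and risks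

Total: 17 steps. Longest linear sequence: 14 steps (steps 1–8 and 12–17); the aldehyde arm (steps 9–11) is 3 steps.

Steps most likely to fail:

1. Step 12 (Proposed new method). Enolisation of the α-branched ester may be too slow, the donor double bond may drift into conjugation before the C–C bond forms, or the two faces of the aldehyde may be poorly differentiated. Fallback by known reactions, setting out from iodide 9 and aldehyde 16 and coming back at lactone 18:
   - The sodium salt of triethyl phosphonoacetate is alkylated with 9 (NaH, THF/DMSO) to ethyl 2-(diethoxyphosphoryl)-2-(chain B)acetate F1.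
   - Horner–Wadsworth–Emmons reaction of F1 with aqueous formaldehyde and K2CO3 gives ethyl 2-(chain B)acrylate F2, which LiOH saponifies to 2-(chain B)acrylic acid F3.
   - Aldehyde 16 is allylated with the appropriate enantiomer of Ipc2B(allyl) (Brown allylation) to (S)-1-(TBDPS-oxy)-2,2-dimethoxyhex-5-en-3-ol F4.
   - Yamaguchi esterification of F4 with F3 gives the diene ester F5.
   - Ring-closing metathesis with the second-generation Grubbs catalyst [RuCl2(=CHPh)(H2IMes)(PCy3)] closes the dihydropyranone 18, whose ring again fixes the Z geometry.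

2. Step 15. The free α-hydroxy ketone may undergo acyloin shift or epimerise, and the acid may strip the allylic silyl ethers before the inductively deactivated ketal opens. Fallback setting out from 21 and coming back at 24:
   - The secondary alcohol is first esterified with diethylphosphonoacetic acid (DCC, DMAP) to the phosphonoacetate F6.
   - Ketal hydrolysis then gives the α-acyloxy ketone F7, which has no free ketol.
   - Intramolecular Horner–Wadsworth–Emmons olefination (LiCl, i-Pr2NEt, MeCN; Masamune–Roush conditions) closes the butenolide 24 directly, bypassing 22 and 23.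

3. Step 2. Hydrogen abstraction may also occur at the propargylic or the chain allylic CH2, and the alkyne may be attacked by hexavalent chromium. Fallback that oxidises before the alkyne is installed, setting out from 1 and coming back at 6:
   - Ketalisation of 1 with ethane-1,2-diol (TsOH) gives the dioxolane F8.
   - The same allylic oxidation gives the enone ketal F9.
   - CBS reduction (here BH3·SMe2 may be used) gives the (S)-alcohol F10, and TBSCl/imidazole the silyl ether F11.
   - PPTS in wet acetone frees the methyl ketone F12.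
   - LiN(i-Pr)2/ClP(O)(OEt)2 gives the enol phosphate F13, and LiN(i-Pr)2 eliminates it to alkyne 6.

Further compounds
F1 | step 12 | ethyl 2-(diethoxyphosphoryl)-2-(chain B)acetate | CCOC(=O)C(CC/C=C(\C)CCC1=C(C)[C@@H](O[Si](C)(C)C(C)(C)C)CCC1(C)C)P(=O)(OCC)OCC
F2 | step 12 | ethyl 2-(chain B)acrylate | C=C(CC/C=C(\C)CCC1=C(C)[C@@H](O[Si](C)(C)C(C)(C)C)CCC1(C)C)C(=O)OCC
F3 | step 12 | 2-(chain B)acrylic acid | C=C(CC/C=C(\C)CCC1=C(C)[C@@H](O[Si](C)(C)C(C)(C)C)CCC1(C)C)C(=O)O
F4 | step 12 | (S)-1-(TBDPS-oxy)-2,2-dimethoxyhex-5-en-3-ol | C=CC[C@H](O)C(OC)(OC)CO[Si](c1ccccc1)(c1ccccc1)C(C)(C)C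
F5 | step 12 | (S)-1-(TBDPS-oxy)-2,2-dimethoxyhex-5-en-3-yl 2-(chain B)acrylate | C=CC[C@H](OC(=O)C(=C)CC/C=C(\C)CCC1=C(C)[C@@H](O[Si](C)(C)C(C)(C)C)CCC1(C)C)C(OC)(OC)CO[Si](c1ccccc1)(c1ccccc1)C(C)(C)C
F6 | step 15 | (diethoxyphosphoryl)acetate of 21 | CC(C)(C)[Si](c1ccccc1)(c1ccccc1)OC/C(CC/C=C(\C)CCC1=C(C)[C@@H](O[Si](C)(C)C(C)(C)C)CCC1(C)C)=C\C[C@H](OC(=O)CP(=O)(OCC)OCC)C(OC)(OC)CO[Si](c1ccccc1)(c1ccccc1)C(C)(C)C
F7 | step 15 | (diethoxyphosphoryl)acetate of 22 | CC(C)(C)[Si](c1ccccc1)(c1ccccc1)OC/C(CC/C=C(\C)CCC1=C(C)[C@@H](O[Si](C)(C)C(C)(C)C)CCC1(C)C)=C\C[C@H](OC(=O)CP(=O)(OCC)OCC)C(=O)CO[Si](c1ccccc1)(c1ccccc1)C(C)(C)C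
F8 | step 2 | 2-methyl-2-[2-(2,6,6-trimethylcyclohex-1-en-1-yl)ethyl]-1,3-dioxolane | CC1(CCC2=C(C)CCCC2(C)C)OCCO1
F9 | step 2 | 2,4,4-trimethyl-3-[2-(2-methyl-1,3-dioxolan-2-yl)ethyl]cyclohex-2-en-1-one | CC1(CCC2=C(C)C(=O)CCC2(C)C)OCCO1
F10 | step 2 | (S)-2,4,4-trimethyl-3-[2-(2-methyl-1,3-dioxolan-2-yl)ethyl]cyclohex-2-en-1-ol | CC1(CCC2=C(C)[C@@H](O)CCC2(C)C)OCCO1
F11 | step 2 | TBS ether of F10 | CC1(CCC2=C(C)[C@@H](O[Si](C)(C)C(C)(C)C)CCC2(C)C)OCCO1
F12 | step 2 | 4-(ring A)butan-2-one | CC(=O)CCC1=C(C)[C@@H](O[Si](C)(C)C(C)(C)C)CCC1(C)C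
F13 | step 2 | diethyl 4-(ring A)but-1-en-2-yl phosphate | C=C(CCC1=C(C)[C@@H](O[Si](C)(C)C(C)(C)C)CCC1(C)C)OP(=O)(OCC)OCC
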